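**Retrosynthetic overview**
- The C8–prenyl bond is cut last, as a Stille coupling on an 8-bromochromanol. The bromine comes with the starting aldehyde and first serves to block the carbon between the two phenols.
- The pyran ring (ring C) is the only ring formed. It comes from 6-endo attack of the C3 phenol on the tertiary carbon of an (R)-prenyl epoxide. The epoxide is made and closed in one flask on the unprotected bromostilbenediol, and the Shi epoxidation sets the only stereocentre.
- The C2-prenyl group comes from alumina-templated ortho-prenylation of 4-bromopinosylvin, where C4 is blocked and C2 equals C6.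
- 4-Bromopinosylvin comes from a Horner–Wadsworth–Emmons olefination followed by O-demethylation. Both benzene rings (A and B) are bought.

Assumption: in the plant the pyran ring arises by epoxidation of the C2-prenyl group of a prenylated pinosylvin, followed by 6-endo attack of the neighbouring phenol. The carbinol centre of the target SMILES is (R).

**Step 1**
Reactants: 1 4-bromo-3,5-dimethoxybenzaldehyde; 2 diethyl benzylphosphonate
Product: 4 (E)-4-bromo-3,5-dimethoxystilbene, via phosphonate carbanion 3 (not isolated)
Conditions: 2, KOtBu, THF, 0 °C; then 1, 0 °C to rt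
Reagents that add atoms: diethyl benzylphosphonate 2, CCOP(=O)(Cc1ccccc1)OCC
Why: The Horner–Wadsworth–Emmons olefination of a non-enolisable aryl aldehyde with a benzylphosphonate anion gives the (E)-stilbene almost exclusively and does not touch the aryl bromide.

**Step 2**
Reactants: 4 (E)-4-bromo-3,5-dimethoxystilbene
Product: 6 4-bromopinosylvin (2-bromo-5-[(E)-2-phenylethenyl]benzene-1,3-diol), via bis(dibromoboryl) ether 5 (not isolated)
Conditions: BBr3 (3 equiv), CH2Cl2, −78 °C to rt; then H2O
Reagents that add atoms: none
Why: Lewis-acid aryl methyl ether cleavage with BBr3 is the standard way from stilbene methyl ethers to hydroxystilbenes, and it comes before any acid-sensitive group is present.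

**Step 3**
Reactants: 6 4-bromopinosylvin; 7 prenol (3-methylbut-2-en-1-ol)
Product: 8 2-bromo-4-(3-methylbut-2-en-1-yl)-5-[(E)-2-phenylethenyl]benzene-1,3-diol (4-bromo-2-prenylpinosylvin)
Conditions: 7 (1.1 equiv), acidic Al2O3, ClCH2CH2Cl, reflux
Reagents that add atoms: prenol 7, CC(C)=CCO
Why: This dehydrative Friedel–Crafts ortho-allylation on acidic alumina delivers the prenyl cation only ortho to an adsorbed phenol, and because bromine blocks the normally preferred carbon between the two OH groups and C2 and C6 are equivalent, only one mono-C-prenyl product can form.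

**Step 4**
Reactants: 8 4-bromo-2-prenylpinosylvin
Product: 10 (3R)-8-bromo-2,2-dimethyl-5-[(E)-2-phenylethenyl]-3,4-dihydro-2H-chromene-3,7-diol, via (R)-epoxide 9 (not isolated)
Conditions: D-fructose-derived Shi ketone (1 equiv, in portions), Oxone (2KHSO5·KHSO4·K2SO4, 1.5 equiv KHSO5), NaHCO3, MeCN/aq. Na2EDTA, pH 7–7.5, 0 °C; extract; then CSA (10 mol%), CH2Cl2, −20 °C
Reagents that add atoms: potassium peroxymonosulfate (active salt of Oxone), [K+].[O-]S(=O)(=O)OO
Why: In this Shi asymmetric epoxidation followed by acid-catalysed 6-endo epoxide opening, the chiral dioxirane attacks the trisubstituted prenyl alkene far faster than the trans-stilbene or the bromine-deactivated resorcinol ring and gives the (R)-epoxide, the near-neutral pH keeps the phenols protonated so no base-induced 5-exo closure occurs, and CSA then drives the C3 phenol onto the tertiary epoxide carbon without touching the C–O bond at the stereocentre, so (R) is carried into the carbinol.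

**Step 5**
Reactants: 10 (3R)-8-bromochromane-3,7-diol; 11 tributyl(3-methylbut-2-en-1-yl)stannane
Product: 12 (3R)-2,2-dimethyl-8-(3-methylbut-2-en-1-yl)-5-[(E)-2-phenylethenyl]-3,4-dihydro-2H-chromene-3,7-diol (target)
Conditions: 11 (1.5 equiv), Pd2(dba)3 (2.5 mol%), P(t-Bu)3 (10 mol%), CsF, 1,4-dioxane, 90 °C
Reagents that add atoms: tributyl(3-methylbut-2-en-1-yl)stannane 11, CCCC[Sn](CCCC)(CCCC)CC=C(C)C
Why: In this Stille coupling the electron-rich, bulky phosphine lets zerovalent palladium insert into the hindered bromophenol, fluoride speeds up transmetalation, reductive elimination at the unhindered allyl terminus gives the linear prenyl group exactly at C8, and the carbinol stereocentre, free OH groups and stilbene are spectators.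

**Compound list**
1 | 4-bromo-3,5-dimethoxybenzaldehyde | COc1cc(C=O)cc(OC)c1Br | starting material
2 | diethyl benzylphosphonate | CCOP(=O)(Cc1ccccc1)OCC | starting material
3 | potassium salt of the diethyl benzylphosphonate carbanion | [K+].CCOP(=O)([CH-]c1ccccc1)OCC | intermediate
4 | (E)-4-bromo-3,5-dimethoxystilbene | COc1cc(/C=C/c2ccccc2)cc(OC)c1Br | intermediate
5 | bis(dibromoboryl) ether of 4-bromopinosylvin | BrB(Br)Oc1cc(/C=C/c2ccccc2)cc(OB(Br)Br)c1Br | intermediate
6 | 2-bromo-5-[(E)-2-phenylethenyl]benzene-1,3-diol (4-bromopinosylvin) | Oc1cc(/C=C/c2ccccc2)cc(O)c1Br | intermediate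
7 | 3-methylbut-2-en-1-ol (prenol) | CC(C)=CCO | starting material
8 | 2-bromo-4-(3-methylbut-2-en-1-yl)-5-[(E)-2-phenylethenyl]benzene-1,3-diol | CC(C)=CCc1c(O)c(Br)c(O)cc1/C=C/c2ccccc2 | intermediate
9 | 2-bromo-4-{[(2R)-3,3-dimethyloxiran-2-yl]methyl}-5-[(E)-2-phenylethenyl]benzene-1,3-diol | CC1(C)O[C@@H]1Cc2c(O)c(Br)c(O)cc2/C=C/c3ccccc3 | intermediate
10 | (3R)-8-bromo-2,2-dimethyl-5-[(E)-2-phenylethenyl]-3,4-dihydro-2H-chromene-3,7-diol | Brc1c(O)cc(/C=C/c2ccccc2)c2c1OC(C)(C)[C@H](O)C2 | intermediate
11 | tributyl(3-methylbut-2-en-1-yl)stannane | CCCC[Sn](CCCC)(CCCC)CC=C(C)C | starting material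
12 | (3R)-2,2-dimethyl-8-(3-methylbut-2-en-1-yl)-5-[(E)-2-phenylethenyl]-3,4-dihydro-2H-chromene-3,7-diol | CC(C)=CCc1c(O)cc(/C=C/c2ccccc2)c2c1OC(C)(C)[C@H](O)C2 | target

**Step count**
Total step count: 5. Longest linear sequence: 5.

**Steps most likely to fail**

Step 4 is the riskiest. The free bromophenols may be partly ionised and oxidised. Some 5-exo closure to the dihydrobenzofuran may occur. Under acid the neighbouring styryl alkene could compete with the phenol for the tertiary cationic centre. The fallback sets the stereocentre by ketone reduction instead of alkene oxidation: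
- It sets out from 8, which is treated with mCPBA in CH2Cl2 at 0 °C and then CSA to give the racemic 8-bromochromane-3,7-diol F2.
- Dess–Martin periodinane oxidises this to the 8-bromo-7-hydroxychroman-3-one F3.
- (S)-Me-CBS oxazaborolidine with catecholborane in toluene at −40 °C reduces the ketone. The quaternary C2 acts as the large group and C4H2 as the small group, which gives the (R)-alcohol.
- The fallback returns to the route at 10.

Step 5 is next. Oxidative addition into an electron-rich bromide flanked by two oxygens is slow, and some branched allyl product is possible. The fallback drops cross-coupling for a Friedel–Crafts prenylation: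
- It sets out from 10, which is reduced with Bu3SnH and AIBN in toluene at 80 °C to the debrominated (3R)-chromane-3,7-diol F4.
- F4 is heated with prenol 7 on acidic Al2O3 in ClCH2CH2Cl. C8 is ortho to both oxygens and C6 is shielded by the styryl group, so C8 should be alkylated preferentially.
- The fallback arrives directly at 12.

Step 3 is third. The position next to the styryl group is hindered, so conversion may be slow. A second prenylation at C6 or acid cyclisation to a chromane may also interfere. The fallback replaces intermolecular C-alkylation with O-alkylation and a sigmatropic shift: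
- It sets out from 6, which reacts with one equivalent of tert-butyl 2-methylbut-3-en-2-yl carbonate and Pd(PPh3)4 (1 mol%) in THF at 0 °C to give the mono(1,1-dimethylallyl) ether F1.
- Heating F1 in N,N-diethylaniline at 160 °C triggers an aromatic Claisen rearrangement to the only free ortho carbon. The para pathway gives the same compound by symmetry.
- The fallback returns to the route at 8.

**Further compounds**
F1 | step 3 | 2-bromo-3-[(2-methylbut-3-en-2-yl)oxy]-5-[(E)-2-phenylethenyl]phenol | C=CC(C)(C)Oc1cc(/C=C/c2ccccc2)cc(O)c1Br
F2 | step 4 | racemic 8-bromo-2,2-dimethyl-5-[(E)-2-phenylethenyl]-3,4-dihydro-2H-chromene-3,7-diol | Brc1c(O)cc(/C=C/c2ccccc2)c2c1OC(C)(C)C(O)C2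
F3 | step 4 | 8-bromo-7-hydroxy-2,2-dimethyl-5-[(E)-2-phenylethenyl]-2H-chromen-3(4H)-one | Brc1c(O)cc(/C=C/c2ccccc2)c2c1OC(C)(C)C(=O)C2
F4 | step 5 | (3R)-2,2-dimethyl-5-[(E)-2-phenylethenyl]-3,4-dihydro-2H-chromene-3,7-diol | Oc1cc(/C=C/c2ccccc2)c2c(c1)OC(C)(C)[C@H](O)C2
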